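**Retrosynthetic overview**

- Target ⇒ 7-hydroxy-8-ketone hydroxy ester (aerobic copper oxidation, then enolisation to the diosphenol) ⇒ 2α,3α-epoxy ketol + (2E,4E,6S)-6-methylocta-2,4-dienoic acid (trans-diaxial epoxide opening sets C2 and C3).
- Epoxy ketol ⇒ bicyclic (4S,5R)-2,9-dien-8-one (α-face epoxidation, α′-hydroxylation).
- Dienone ⇒ ten-membered (2E,5Z,7E)-3,7-dimethylcyclodecatrienone: transannular C5–C10 cation–olefin closure, then 1,2-H (C5→C4) and 1,2-Me (C10→C5) shifts, the laboratory version of germacrene A → eudesmyl cation → eremophilane; this single enantioselective step sets C4 and C5.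
- Macrocycle ⇒ open-chain tetraenone (ring-closing metathesis at C2=C3) ⇒ (E)-alkenyl iodide (from pent-1-en-4-yne) + Weinreb amide (from methyl 4-oxobutanoate); side-chain acid from (S)-2-methylbutan-1-ol.
- Ring order: the ten-membered carbocycle first, then rings A and B together in the transannular step; no ring is made afterwards.

Assumption: the (S)-oxazaborolidinium catalyst of step 7 is taken to favour the (4S,5R) dienone; if the opposite sense is found, its (R)-enantiomer is used and nothing else changes.

Eremophilane numbering (C1–C10, methyls on C4 and C5) is used for the bicyclic compounds; β is the face of the two methyl groups.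

**Step 1**
Reactants: 1 methyl 4-oxobutanoate; 2 2-(triphenylphosphoranylidene)propanal
Product: 3 methyl (4E)-5-methyl-6-oxohex-4-enoate
Conditions: CH2Cl2, 40 °C, 12 h
Reagents that add atoms: none
Why: Wittig olefination with a formyl-stabilised ylide is under thermodynamic control and gives the (E)-2-methyl enal (>95:5), and the saturated aldehyde of 1 reacts far faster than the conjugated aldehyde of 3, so the ylide adds only once.

**Step 2**
Reactants: 3 methyl (4E)-5-methyl-6-oxohex-4-enoate
Product: 4 methyl (4E)-5-methylhepta-4,6-dienoate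
Conditions: Ph3PCH3Br, KOtBu, THF, 0 °C → rt
Reagents that add atoms: methyltriphenylphosphonium bromide, C[P+](c1ccccc1)(c1ccccc1)c1ccccc1.[Br-]
Why: Wittig methylenation with the non-stabilised ylide is fast at the aldehyde at 0 °C, leaves the methyl ester and the trisubstituted olefin geometry untouched and gives the (E)-1,3-diene.

**Step 3**
Reactants: 4 methyl (4E)-5-methylhepta-4,6-dienoate
Product: 5 (4E)-N-methoxy-N,5-dimethylhepta-4,6-dienamide
Conditions: MeNH(OMe)·HCl, i-PrMgCl, THF, −20 °C
Reagents that add atoms: N,O-dimethylhydroxylamine hydrochloride, CNOC.Cl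
Why: Weinreb amide formation by aminolysis of the ester with the magnesium amide of N,O-dimethylhydroxylamine; the diene is inert and the amide later allows a single addition of the alkenyllithium.

**Step 4**
Reactants: 6 pent-1-en-4-yne
Product: 8 (1E)-1-iodo-2-methylpenta-1,4-diene, via alkenyldimethylalane 7 (not isolated)
Conditions: AlMe3 (2 equiv), Cp2ZrCl2 (20 mol %), CH2Cl2, 0 °C → rt; then I2, THF, −30 → 0 °C
Reagents that add atoms: trimethylaluminium, C[Al](C)C; iodine, [I][I]
Why: Negishi zirconium-catalysed carboalumination adds methyl and aluminium syn across the terminal alkyne with methyl on the internal carbon (the isolated alkene does not react), and iodinolysis of the C–Al bond with retention gives the (E)-alkenyl iodide.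

**Step 5**
Reactants: 8 (1E)-1-iodo-2-methylpenta-1,4-diene; 5 (4E)-N-methoxy-N,5-dimethylhepta-4,6-dienamide
Product: 10 (4E,9E)-4,10-dimethyldodeca-1,4,9,11-tetraen-6-one, via alkenyllithium 9 (not isolated)
Conditions: 8, t-BuLi (2 equiv), Et2O, −78 °C; then 5, −78 → 0 °C; aq NH4Cl
Reagents that add atoms: none
Why: Lithium–iodine exchange proceeds with retention of olefin geometry and the alkenyllithium acylates the Weinreb amide once through the stable chelated tetrahedral adduct (Weinreb ketone synthesis), giving the (E)-enone with the (E)-diene untouched.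

**Step 6**
Reactants: 10 (4E,9E)-4,10-dimethyldodeca-1,4,9,11-tetraen-6-one
Product: 11 (2E,5Z,7E)-3,7-dimethylcyclodeca-2,5,7-trien-1-one
Conditions: second-generation Hoveyda–Grubbs catalyst (C31H38Cl2N2ORu, 10 mol %), CH2Cl2 (1 mM), 40 °C, argon purge
Reagents that add atoms: none
Why: Ring-closing olefin metathesis joins the only two monosubstituted olefin ends (the trisubstituted olefins and the enone are too hindered to enter the catalytic cycle), high dilution suppresses dimers, the ten-membered ring forces the new C2=C3 bond to be Z, and closures of ten-membered germacrane-type carbocycles by RCM are the precedent.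

**Step 7**
Reactants: 11 (2E,5Z,7E)-3,7-dimethylcyclodeca-2,5,7-trien-1-one
Product: 14 (4S,5R)-11,12,13-trinoreremophila-2,9-dien-8-one, via cyclohexenyl cation enolate 12 (not isolated), via C5 cation enolate 13 (not isolated)
Conditions: (S)-1-(2-methylphenyl)-3,3-diphenyltetrahydro-1H,3H-pyrrolo[1,2-c][1,3,2]oxazaborole (C24H24BNO, 20 mol %), HN(SO2CF3)2 (18 mol %), CH2Cl2, −78 → −20 °C
Reagents that add atoms: none
Why: Proposed new method: the cationic oxazaborolidine binds the ketone of 11 and makes C10 a tertiary-cation equivalent, the (E)-trisubstituted olefin of the diene attacks it across the ring through C5 in a chair–chair (trans-fused) array to give 12 (C10 methyl and C5–H anti and axial), the axial C5–H then shifts to C4 on the α face to give 13 (setting C4 and leaving the 2,3-olefin), and the axial C10 methyl shifts to C5 on the β face while the enolate closes back to the enone and frees the catalyst (setting C5), so the two methyls end cis and the chiral Lewis acid decides which enantiomer forms; the closest known chemistry is the MeAlCl2-induced addition of olefins to enones, whose zwitterions end by a 1,2-hydride and then a 1,2-alkyl shift back to a carbonyl compound, together with the acid-induced transannular cyclisation of germacrone to eudesmanes and enone activation by chiral oxazaborolidinium salts.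

**Step 8**
Reactants: 14 (4S,5R)-11,12,13-trinoreremophila-2,9-dien-8-one
Product: 15 (2R,3S,4R,5R)-2,3-epoxy-11,12,13-trinoreremophil-9-en-8-one (2α,3α-epoxide)
Conditions: mCPBA (1.1 equiv), CH2Cl2, 0 °C
Reagents that add atoms: 3-chloroperoxybenzoic acid, OOC(=O)c1cccc(Cl)c1
Why: Prilezhaev epoxidation is chemoselective for the isolated cis-olefin over the electron-poor enone and the peracid attacks the α face, anti to the pseudoaxial angular methyl on C5 and the C4 methyl (the same bias that gives 2α,3α-epoxides from 2-ene steroids), which sets C2 and C3 of the epoxide.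

**Step 9**
Reactants: 15 (2R,3S,4R,5R)-2,3-epoxy-11,12,13-trinoreremophil-9-en-8-one
Product: 17 (2R,3S,4R,5R,7R)-2,3-epoxy-7-hydroxy-11,12,13-trinoreremophil-9-en-8-one, via potassium enolate 16 (not isolated)
Conditions: KN(SiMe3)2 (1.1 equiv), THF, −78 °C; then 2-(phenylsulfonyl)-3-phenyloxaziridine, −78 °C; aq NH4Cl
Reagents that add atoms: 2-(phenylsulfonyl)-3-phenyloxaziridine, O=S(=O)(c1ccccc1)N1OC1c1ccccc1
Why: Kinetic deprotonation of the enone at C7 (α′, −78 °C, hindered amide base) and Davis oxidation of the cross-conjugated enolate by the N-sulfonyloxaziridine give the α′-hydroxy ketone, the oxygen entering anti to the angular methyl (7α); this centre is made planar again in the last step.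

**Step 10**
Reactants: 18 (S)-2-methylbutan-1-ol
Product: 19 (S)-2-methylbutanal
Conditions: TEMPO (C9H18NO, 10 mol %), PhI(OAc)2 (1.1 equiv), CH2Cl2, rt
Reagents that add atoms: none
Why: TEMPO/PhI(OAc)2 oxidation (oxoammonium mechanism) stops at the aldehyde under non-basic conditions, so the α-stereocentre is not epimerised; the aldehyde is used at once as its solution.

**Step 11**
Reactants: 19 (S)-2-methylbutanal; 20 triethyl (2E)-4-phosphonobut-2-enoate
Product: 22 ethyl (2E,4E,6S)-6-methylocta-2,4-dienoate, via lithiated phosphonate 21 (not isolated)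
Conditions: LiN(SiMe3)2, THF, −78 → 0 °C
Reagents that add atoms: none
Why: Horner–Wadsworth–Emmons olefination with the vinylogous phosphonate forms the new C4=C5 bond E and keeps the 2E bond, and the low-temperature lithium base avoids enolisation of the α-branched aldehyde, so C6 stays S.

**Step 12**
Reactants: 22 ethyl (2E,4E,6S)-6-methylocta-2,4-dienoate
Product: 23 (2E,4E,6S)-6-methylocta-2,4-dienoic acid
Conditions: LiOH, THF/H2O, rt; then 1 M HCl
Reagents that add atoms: lithium hydroxide, [Li+].[OH-]
Why: Saponification of the ethyl ester with LiOH does not touch the diene or the remote stereocentre.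

**Step 13**
Reactants: 17 (2R,3S,4R,5R,7R)-2,3-epoxy-7-hydroxy-11,12,13-trinoreremophil-9-en-8-one; 23 (2E,4E,6S)-6-methylocta-2,4-dienoic acid
Product: 24 (2R,3R,4R,5R,7R)-2,7-dihydroxy-8-oxo-11,12,13-trinoreremophil-9-en-3-yl (2E,4E,6S)-6-methylocta-2,4-dienoate
Conditions: 23 (1.5 equiv), Co(salen) (C16H14CoN2O2, 10 mol %), i-Pr2NEt (1 equiv), air, t-BuOMe, 25 °C
Reagents that add atoms: none
Why: Carboxylate opening of the epoxide under cobalt–salen catalysis (the trivalent cobalt carboxylate formed in the flask from the divalent complex, air and 23 activates the epoxide and delivers the carboxylate) follows the Fürst–Plattner rule: attack at C3 from the β face gives the trans-diaxial chair directly, so C3 is inverted to the 3β-ester and C2 keeps its 2α-oxygen, just as 2α,3α-epoxy steroids open at the carbon syn-axial to the angular methyl.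

**Step 14**
Reactants: 24 (2R,3R,4R,5R,7R)-2,7-dihydroxy-8-oxo-11,12,13-trinoreremophil-9-en-3-yl (2E,4E,6S)-6-methylocta-2,4-dienoate
Product: 26 Septeremophilane G, via 7,8-diketone 25 (not isolated)
Conditions: Cu(OAc)2 (20 mol %), O2 (1 atm), MeOH, rt
Reagents that add atoms: none
Why: Cu(OAc)2/O2 oxidation is specific for α-hydroxy ketones (via the copper enediolate) and leaves the isolated C2 alcohol and the dienoate alone; the resulting 7,8-diketone enolises towards C6 to the cross-conjugated diosphenol, which is the natural tautomer.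

**Compound list**

1 | methyl 4-oxobutanoate | COC(=O)CCC=O | starting material
2 | 2-(triphenylphosphoranylidene)propanal | CC(C=O)=P(c1ccccc1)(c1ccccc1)c1ccccc1 | starting material
3 | methyl (4E)-5-methyl-6-oxohex-4-enoate | COC(=O)CC/C=C(\C)C=O | intermediate
4 | methyl (4E)-5-methylhepta-4,6-dienoate | COC(=O)CC/C=C(\C)C=C | intermediate
5 | (4E)-N-methoxy-N,5-dimethylhepta-4,6-dienamide | CON(C)C(=O)CC/C=C(\C)C=C | intermediate
6 | pent-1-en-4-yne | C=CCC#C | starting material
7 | dimethyl[(1E)-2-methylpenta-1,4-dien-1-yl]alumane (Al cis to methyl) | C[Al](C)/C=C(C)/CC=C | intermediate (not isolated)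
8 | (1E)-1-iodo-2-methylpenta-1,4-diene | I/C=C(C)/CC=C | intermediate
9 | [(1E)-2-methylpenta-1,4-dien-1-yl]lithium | [Li]/C=C(C)/CC=C | intermediate (not isolated)
10 | (4E,9E)-4,10-dimethyldodeca-1,4,9,11-tetraen-6-one | C=CC/C(C)=C/C(=O)CC/C=C(\C)C=C | intermediate
11 | (2E,5Z,7E)-3,7-dimethylcyclodeca-2,5,7-trien-1-one (C8 ketone, 9E-enone, 2Z,4E-diene in eremophilane numbering) | O=C1/C=C(C)/C/C=C\C(C)=C\CC1 | intermediate
12 | cyclohexenyl cation enolate: trans-fused bicycle after C5–C10 bond formation, 10-methyl β, 5-H α, cation spread over C2–C3–C4, enolate oxygen bound to boron | [O-]C1=C[C@@]2(C)CC=C[C+](C)[C@@H]2CC1 | intermediate (not isolated)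
13 | C5 cation enolate: same skeleton after the C5→C4 hydride shift, 4-H α, 4-methyl β, 10-methyl β, cation at C5 | [O-]C1=C[C@@]2(C)CC=C[C@H](C)[C+]2CC1 | intermediate (not isolated)
14 | (4S,5R)-11,12,13-trinoreremophila-2,9-dien-8-one = (4aR,5S)-4a,5-dimethyl-4,4a,5,8-tetrahydronaphthalen-2(3H)-one, methyls cis | C1=CCC2=CC(=O)CC[C@]2(C)[C@H]1C | intermediate
15 | (2R,3S,4R,5R)-2,3-epoxy-11,12,13-trinoreremophil-9-en-8-one, epoxide α (anti to both methyls) | O1[C@@H]2[C@H]1CC3=CC(=O)CC[C@]3(C)[C@H]2C | intermediate
16 | potassium 7,8-enolate of 15 (cross-conjugated dienolate) | O1[C@@H]2[C@H]1CC3=CC(O[K])=CC[C@]3(C)[C@H]2C | intermediate (not isolated)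
17 | (2R,3S,4R,5R,7R)-2,3-epoxy-7-hydroxy-11,12,13-trinoreremophil-9-en-8-one, 7-OH α | O1[C@@H]2[C@H]1CC3=CC(=O)[C@H](O)C[C@]3(C)[C@H]2C | intermediate
18 | (S)-2-methylbutan-1-ol | CC[C@H](C)CO | starting material
19 | (S)-2-methylbutanal | CC[C@H](C)C=O | intermediate
20 | triethyl (2E)-4-phosphonobut-2-enoate | CCOC(=O)/C=C/CP(=O)(OCC)OCC | starting material
21 | lithium salt of the γ-carbanion of 20 | CCOC(=O)/C=C/[CH-]P(=O)(OCC)OCC.[Li+] | intermediate (not isolated)
22 | ethyl (2E,4E,6S)-6-methylocta-2,4-dienoate | CC[C@H](C)/C=C/C=C/C(=O)OCC | intermediate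
23 | (2E,4E,6S)-6-methylocta-2,4-dienoic acid | CC[C@H](C)/C=C/C=C/C(=O)O | intermediate
24 | (2R,3R,4R,5R,7R)-2,7-dihydroxy-8-oxo-11,12,13-trinoreremophil-9-en-3-yl (2E,4E,6S)-6-methylocta-2,4-dienoate, 2-OH α axial, 3-ester β axial | CC[C@H](C)/C=C/C=C/C(=O)O[C@H]1[C@H](O)CC2=CC(=O)[C@H](O)C[C@]2(C)[C@H]1C | intermediate
25 | (2R,3R,4R,5R)-2-hydroxy-7,8-dioxo-11,12,13-trinoreremophil-9-en-3-yl (2E,4E,6S)-6-methylocta-2,4-dienoate | CC[C@H](C)/C=C/C=C/C(=O)O[C@H]1[C@H](O)CC2=CC(=O)C(=O)C[C@]2(C)[C@H]1C | intermediate (not isolated)
26 | Septeremophilane G, (2R,3R,4R,5S)-2,7-dihydroxy-8-oxo-11,12,13-trinoreremophila-6,9-dien-3-yl (2E,4E,6S)-6-methylocta-2,4-dienoate | CC[C@H](C)/C=C/C=C/C(=O)O[C@H]1[C@H](O)CC2=CC(=O)C(O)=C[C@]2(C)[C@H]1C | target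

**Step count**

Total: 14 steps. Longest linear sequence: 10 steps (1, 2, 3, 5, 6, 7, 8, 9, 13, 14) from methyl 4-oxobutanoate; step 4 and steps 10–12 are side branches.

**Steps most likely to fail, with fallbacks**

Step 6, the ten-membered ring closure, may give dimers or stall because the E,Z,E-trienone ring is strained. The fallback sets out from 10 and comes back at 14, and it reverses the order of events. The Lewis-acid conditions of step 7 are applied to the open-chain tetraenone 10. C5 then attacks C10 to close ring B alone through a chair in which the (E)-enone places the C10 methyl axial and the dienyl arm sits equatorial. The same hydride and methyl shifts follow and give (4R)-4-[(2S)-but-3-en-2-yl]-4-methyl-3-(prop-2-en-1-yl)cyclohex-2-en-1-one F1. Ring A is then closed as an unstrained cyclohexene by metathesis of its two vinyl ends (second-generation Grubbs catalyst, C46H65Cl2N2PRu, CH2Cl2, 40 °C), which gives 14.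

Step 7, the transannular cascade, may turn over poorly with the chiral boron Lewis acid or give low enantiomeric excess; proton loss from the cyclohexenyl cation is the main competing path. The fallback sets out from 11 and comes back at 15, and it moves the source of absolute configuration out of the cascade. The cascade is run with achiral MeAlCl2 (2 equiv, CH2Cl2, −78 → 0 °C), which gives 14 together with its mirror image, (4R,5S)-11,12,13-trinoreremophila-2,9-dien-8-one F2. The mixture is then epoxidised under kinetic resolution with a Shi-type chiral dioxirane (glucose-derived oxazolidinone ketone used as whichever enantiomer delivers 15, KHSO5 as oxidant, buffered MeCN/water, 0 °C) to about half conversion. This turns 14 into 15 and leaves F2 behind for separation.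

Step 13, the opening of the hindered epoxide at C3 by the dienoic acid, may be slow or may give some C2 attack through the flipped chair. The fallback sets out from 17 and comes back at 24, and it separates C–O bond formation from acylation.
- Acid-catalysed hydrolysis (HClO4 cat., THF/H2O) lets water, the smallest nucleophile, open the epoxide trans-diaxially to (2R,3R,4R,5R,7R)-2,3,7-trihydroxy-11,12,13-trinoreremophil-9-en-8-one F3.
- The two less hindered hydroxyls are silylated (Et3SiCl, imidazole, CH2Cl2, −20 °C) to the 2,7-bis(triethylsilyl) ether F4.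
- The remaining 3β-hydroxyl is esterified with 23 through the mixed anhydride (2,4,6-trichlorobenzoyl chloride, Et3N, DMAP, toluene) to the bis-silylated ester F5.
- HF·pyridine in THF removes both silyl groups and gives 24.

**Further compounds**

F1 | step 6 | (4R)-4-[(2S)-but-3-en-2-yl]-4-methyl-3-(prop-2-en-1-yl)cyclohex-2-en-1-one | C=CCC1=CC(=O)CC[C@]1(C)[C@@H](C)C=C
F2 | step 7 | (4R,5S)-11,12,13-trinoreremophila-2,9-dien-8-one (enantiomer of 14) | C1=CCC2=CC(=O)CC[C@@]2(C)[C@@H]1C
F3 | step 13 | (2R,3R,4R,5R,7R)-2,3,7-trihydroxy-11,12,13-trinoreremophil-9-en-8-one | O[C@H]1[C@H](O)CC2=CC(=O)[C@H](O)C[C@]2(C)[C@H]1C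
F4 | step 13 | 2,7-bis(triethylsilyl) ether of F3 | O[C@H]1[C@H](O[Si](CC)(CC)CC)CC2=CC(=O)[C@H](O[Si](CC)(CC)CC)C[C@]2(C)[C@H]1C
F5 | step 13 | 2,7-bis(triethylsilyl) ether of 24 | CC[C@H](C)/C=C/C=C/C(=O)O[C@H]1[C@H](O[Si](CC)(CC)CC)CC2=CC(=O)[C@H](O[Si](CC)(CC)CC)C[C@]2(C)[C@H]1C
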